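Readings and results stem from a simulated flask with constants of no real substance; the scatter is artificial.

Read the recipes and the west run first; the minutes of the meeting follow them.

| flask | starting material | precatalyst | temperature | remark | time |
|---|---|---|---|---|---|
| west | 1.8 M | 0.1 mol% | 120 °C | run made earlier |  |
| violet | 1.2 M | 0.1 mol% | 120 °C |  | 10 min |
| ochre | 1.2 M | 0.1 mol% |  | at 90 °C until 2.0 min, from then on at 150 °C | 10 min |
| red | 1.2 M | 0.1 mol% | 150 °C |  | 10 min |
| teal | 1.2 M | 0.1 mol% | 90 °C |  | 10 min |

west run (percent of the starting material charged)

| time / min | target / % | starting material / % |
|---|---|---|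
| 0.250 | 11.0 | 72.2 |
| 0.417 | 19.8 | 62.0 |
| 0.833 | 29.1 | 38.9 |
| 1.50 | 40.5 | 21.1 |
| 3.00 | 47.3 | 2.7 |

(each reading ± 1 percentage point)

- in a conversion other conformer counts as not yet reacted
- the earlier runs do not show what temperature does; that part of a forecast is a guess
- no earlier run changes the charge of precatalyst; that part of a forecast is a guess

- the best flask by amount of target, in percent of the starting material charged; "all alike" if 1.5 percentage points covers them all (violet / ochre / red / teal / all alike)
- amount of target at the end, in percent of the starting material charged, violet
- amount of target at the end, in percent of the starting material charged, ochre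
- amount of target at the end, in percent of the starting material charged, red
- amount of target at the end, in percent of the starting material charged, teal

**Minutes.** The kineticist reported that the west run looks first order in starting material, so that its amount A obeys dA/dt = −kA, which integrates to a straight line in ln A against time. From the first and last readings she read k = 1.19 min⁻¹, a pseudo-first-order constant. Its half-life τ = ln(2)/k = 0.580 min she named the conversion clock.

She argued that violet's 10 min holds 17.2 clocks, so conversion there should be complete. The west run's last readings put target at 48.6 % of the material converted, and that was her figure for violet.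

The sceptic objected that τ belongs to 1.8 M, 120 °C and 0.1 mol%, and that the west run does not vary heat or loading. He proposed a rule for any one temperature and loading: target survives better the shorter τ is against the half-life of whatever consumes target. He warned that heat might reverse that order, and the kineticist agreed that she had no number for it.

The forecast was then read: red best, with violet 49 % (46 % to 54 %), ochre 50 % (42 % to 58 %), red 51 % (41 % to 61 %) and teal 44 % (33 % to 52 %). It noted: “Temperature effects are a guess”.

**Result.** Violet gave 46.4 %, ochre 33.4 %, red 33.6 % and teal 41.0 %, so violet was best, and red fell 17 percentage points below the forecast.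

    starting material ⇌ other conformer (K = 0.347, k = 0.222 min⁻¹, Ea = 103 kJ mol⁻¹, ΔH = −31.0 kJ mol⁻¹)
    starting material + catalyst → catalyst + target (k = 102 M⁻¹ min⁻¹, Ea = 58.0 kJ mol⁻¹)
    catalyst + other conformer → catalyst + isomer of the product (k = 291 M⁻¹ min⁻¹, Ea = 37.0 kJ mol⁻¹)
    starting material + target → side product (k = 0.0472 M⁻¹ min⁻¹, Ea = 92.0 kJ mol⁻¹)
    precatalyst → catalyst (k = 1.44 min⁻¹, Ea = 96.0 kJ mol⁻¹)
    (constants at 90 °C)

Red fell short mainly through the step starting material + target → side product: with that step struck out, red holds 92.1 % instead of 33.6 %. The sceptic's rule reads ochre roughly, since the clock of 0.580 min was read at 120 °C in the west run: at 2.16 min, ochre's half-life of target by that step was 0.33 min, shorter than that clock.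

Now take a neighbour of ochre, the same flask with 0.4 mol% of precatalyst. If the clock shortens in step with loading, which is a guess, τ goes from 0.580 min to 0.145 min, so the rule expects target to survive better there. The computed neighbour holds 61.7 %, against 33.4 % in ochre.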